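**Retrosynthetic overview**

1. Feature: ring A (C1, C10–C14) and the ten-membered ring (C1–C10) share only the bond C1–C10, so the periphery C1→C14 is a 14-membered cembrane ring; the quaternary C1, the oxygen on C2 and the exocyclic C11=C20 are what an allylsilane leaves when it opens a C1–C2 epoxide across that ring.
2. Key disconnection: C1–C10, a transannular epoxide–allylsilane cyclisation of a 14-membered 1,2-epoxy cembranolide; it forms ring A and the ten-membered ring together, with the γ-lactone already in place.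
3. The 14-membered ring is opened at C11–C12 (ring-closing B-alkyl Suzuki coupling on a 1,1-dichloroalkene, then Me3SiCH2 on C11 by Negishi coupling) and at C4–C5 (B-alkyl Suzuki coupling of a Z bromoalkene).
4. Fragments: a lactone core C5–C11/C16–C19 from diacetone-D-glucose (C7 and C9 from the sugar, C8 by aldol on the 3-ulose) and an epoxy iodide C1–C4/C12–C15; the epoxide is made by Sharpless epoxidation before ring closure, because epoxidation of the macrocycle would have to choose among three trisubstituted alkenes, the allylsilane included.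
5. Ring order: γ-lactone (step 10), 14-membered carbocycle (step 22), ring A plus ten-membered ring (step 24); then 2-O-propanoylation, desilylation and 9,14-di-O-acetylation.

Key step: step 24

Remark: briarane numbering is used throughout (sugar C1–C5 become C6–C10; the propanoate carbons are C19, C17, C18); C17 is carried as both epimers until step 11 and the lactol as both anomers, so these centres have no stereo label in the SMILES until they are fixed; O9 carries a triisopropylsilyl group so that it survives the acidic lactonisation; the three starting materials are commercial.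

**Route**

Step 1
Reactants: 1 1,2:5,6-di-O-isopropylidene-α-D-glucofuranose (diacetone-D-glucose)
Product: 2 1,2:5,6-di-O-isopropylidene-α-D-ribo-hexofuranos-3-ulose
Conditions: Dess–Martin periodinane, CH2Cl2, rt
Reagents that add atoms: none
Why: Dess–Martin oxidation of the only free hydroxyl gives the ketone on which C8 is built, the two acetals being inert and no stereocentre being formed.

Step 2
Reactants: 2 1,2:5,6-di-O-isopropylidene-α-D-ribo-hexofuranos-3-ulose; 3 tert-butyl propanoate
Product: 5 3-C-[1-(tert-butoxycarbonyl)ethyl]-1,2:5,6-di-O-isopropylidene-α-D-allofuranose (C17 epimers), via lithium ester enolate 4 (not isolated)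
Conditions: LiN(iPr)2, THF, −78 °C; then 2, −78 °C; aq. NH4Cl at −78 °C
Reagents that add atoms: none
Why: Aldol addition of the lithium ester enolate to the ketone from the convex β-face, anti to the ring-fused 1,2-acetonide (the face taken by hydride and carbon nucleophiles on this ulose), sets C8 with its hydroxyl cis to O7, while C17 forms as both epimers and is set in step 11.

Step 3
Reactants: 5 3-C-[1-(tert-butoxycarbonyl)ethyl]-1,2:5,6-di-O-isopropylidene-α-D-allofuranose
Product: 6 3-C-[1-(tert-butoxycarbonyl)ethyl]-1,2-O-isopropylidene-α-D-allofuranose (5,6-diol)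
Conditions: 70% aq. AcOH, rt
Reagents that add atoms: none
Why: Selective acetal hydrolysis, the terminal 5,6-dioxolane opening much faster than the ring-fused 1,2-acetal and the tert-butyl ester surviving.

Step 4
Reactants: 6 3-C-[1-(tert-butoxycarbonyl)ethyl]-1,2-O-isopropylidene-α-D-allofuranose
Product: 7 3-C-[1-(tert-butoxycarbonyl)ethyl]-1,2-O-isopropylidene-α-D-ribo-pentodialdo-1,4-furanose (C10 aldehyde)
Conditions: NaIO4, THF/H2O, 0 °C
Reagents that add atoms: none
Why: Malaprade glycol cleavage removes the sixth sugar carbon and gives the C10 aldehyde under neutral conditions that should not epimerise C9 or provoke retro-aldol at C8.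

Step 5
Reactants: 7 3-C-[1-(tert-butoxycarbonyl)ethyl]-1,2-O-isopropylidene-α-D-ribo-pentodialdo-1,4-furanose
Product: 8 3-C-[1-(tert-butoxycarbonyl)ethyl]-6,6-dichloro-5,6-dideoxy-1,2-O-isopropylidene-α-D-ribo-hex-5-enofuranose (C10H=C11Cl2)
Conditions: PPh3, BrCCl3, MeCN, 0 °C → rt
Reagents that add atoms: bromotrichloromethane, ClC(Cl)(Cl)Br
Why: Wittig-type dichloromethylenation by Ph3P=CCl2 formed in the flask leaves C9 untouched and stores C10=C11 as a 1,1-dichloroalkene that is stable to acid and base and inert to the palladium catalysts used before step 22.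

Step 6
Reactants: 8 3-C-[1-(tert-butoxycarbonyl)ethyl]-6,6-dichloro-5,6-dideoxy-1,2-O-isopropylidene-α-D-ribo-hex-5-enofuranose
Product: 9 3-C-[1-(tert-butoxycarbonyl)ethyl]-6,6-dichloro-5,6-dideoxy-2,3-O-isopropylidene-D-ribo-hex-5-enofuranose (lactol at C6, both anomers; acetonide on O7 and O8)
Conditions: CSA (10 mol %), acetone, rt
Reagents that add atoms: none
Why: Acid-catalysed acetal migration under thermodynamic control, the dioxolane on the cis-2,3-diol (O7 and the tertiary O8) being the favoured acetonide as it is for ribose, so that C6 is freed as a lactol while O7 and O8 stay blocked.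

Step 7
Reactants: 9 3-C-[1-(tert-butoxycarbonyl)ethyl]-6,6-dichloro-5,6-dideoxy-2,3-O-isopropylidene-D-ribo-hex-5-enofuranose
Product: 10 open-chain tert-butyl ester with C6H=C5Br2 and C10H=C11Cl2 ends, O7 and O8 joined as acetonide, free 9-hydroxyl (C7, C8, C9 as in the target)
Conditions: CBr4, PPh3, Zn, CH2Cl2, rt; then 9, rt
Reagents that add atoms: tetrabromomethane, BrC(Br)(Br)Br
Why: Ramirez dibromo-olefination (first half of the Corey–Fuchs sequence) on the hydroxy-aldehyde tautomer of the lactol opens the furanose and releases the former ring oxygen O9 as the only free hydroxyl, zinc removing Ph3PBr2 so that this hydroxyl is not brominated.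

Step 8
Reactants: 10 open-chain dibromo alcohol
Product: 11 9-O-triisopropylsilyl ether of 10
Conditions: TIPSOTf, 2,6-lutidine, CH2Cl2, 0 °C
Reagents that add atoms: triisopropylsilyl trifluoromethanesulfonate, CC(C)[Si](OS(=O)(=O)C(F)(F)F)(C(C)C)C(C)C
Why: Silylation of the single free hydroxyl with a silyl triflate, the triisopropylsilyl ether being chosen because it should survive the acid of step 10 and later shield O9 from the Lewis acid of step 24.

Step 9
Reactants: 11 9-O-triisopropylsilyl dibromoalkene
Product: 12 Z bromoalkene C6H=C5(Br)CH3 (methyl C16 trans to C7), otherwise as 11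
Conditions: MeZnCl, PdCl2(DPEphos) (5 mol %), THF, 0 °C → rt
Reagents that add atoms: methylzinc chloride, C[Zn]Cl
Why: Negishi coupling in its trans-selective mono-alkylation mode, oxidative addition taking the C–Br bond trans to C7 so that C16 ends trans to C7 and the remaining bromide cis (Z), while the C–Cl bonds react far more slowly.

Step 10
Reactants: 12 Z bromoalkene acetonide tert-butyl ester
Product: 13 γ-lactone (O7–C19) with free 8-hydroxyl, 9-OTIPS, Z bromoalkene and dichloroalkene (C17 epimers)
Conditions: TsOH·H2O (0.3 equiv), H2O (3 equiv), toluene, 70 °C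
Reagents that add atoms: none
Why: Acid hydrolysis of the acetonide and acidolysis of the tert-butyl ester are followed by lactonisation, and because O9 is silylated and O8 is tertiary only O7 can close the five-membered lactone.

Step 11
Reactants: 13 γ-lactone (C17 epimers)
Product: 14 lactone core with methyl C18 cis to the 8-hydroxyl (17R; C7, C8, C9, C17 as in the target)
Conditions: DBU, toluene, 40 °C
Reagents that add atoms: none
Why: Base-mediated epimerisation α to the lactone carbonyl under thermodynamic control should put C18 trans to the bulky C9 branch on C8, which is the C17 configuration of the target.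

Step 12
Reactants: 15 3-[(4-methoxybenzyl)oxy]propan-1-ol
Product: 16 3-[(4-methoxybenzyl)oxy]propanal
Conditions: Dess–Martin periodinane, NaHCO3, CH2Cl2, rt
Reagents that add atoms: none
Why: Dess–Martin oxidation of the primary alcohol to the aldehyde (C2), the PMB ether being inert.

Step 13
Reactants: 16 3-[(4-methoxybenzyl)oxy]propanal
Product: 17 methyl (2Z)-5-[(4-methoxybenzyl)oxy]-2-methylpent-2-enoate
Conditions: (CF3CH2O)2P(O)CH(CH3)CO2CH3, KN(SiMe3)2, 18-crown-6, THF, −78 °C
Reagents that add atoms: methyl 2-[bis(2,2,2-trifluoroethoxy)phosphoryl]propanoate, COC(=O)C(C)P(=O)(OCC(F)(F)F)OCC(F)(F)F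
Why: Still–Gennari olefination, fast irreversible elimination from the trifluoroethyl phosphonate adduct giving the Z trisubstituted enoate with C14 cis to C3.

Step 14
Reactants: 17 methyl (2Z)-5-[(4-methoxybenzyl)oxy]-2-methylpent-2-enoate
Product: 18 (2Z)-5-[(4-methoxybenzyl)oxy]-2-methylpent-2-en-1-ol
Conditions: iBu2AlH (2.5 equiv), CH2Cl2, −78 °C
Reagents that add atoms: none
Why: 1,2-Reduction of the ester by the aluminium hydride gives the allylic alcohol with the Z geometry retained.

Step 15
Reactants: 18 (2Z)-5-[(4-methoxybenzyl)oxy]-2-methylpent-2-en-1-ol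
Product: 19 (2S,3R)-2,3-epoxy-5-[(4-methoxybenzyl)oxy]-2-methylpentan-1-ol
Conditions: Ti(OiPr)4 (10 mol %), L-(+)-diethyl tartrate (12 mol %), t-BuOOH, 4 Å MS, CH2Cl2, −20 °C
Reagents that add atoms: tert-butyl hydroperoxide, CC(C)(C)OO
Why: Sharpless asymmetric epoxidation, the L-(+)-tartrate catalyst delivering oxygen to the face that gives the (2S,3R) cis-epoxide and so setting C1 and C2 by reagent control.

Step 16
Reactants: 19 (2S,3R)-2,3-epoxy-5-[(4-methoxybenzyl)oxy]-2-methylpentan-1-ol
Product: 20 (2R,3R)-2,3-epoxy-5-[(4-methoxybenzyl)oxy]-2-methylpentanal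
Conditions: Dess–Martin periodinane, NaHCO3, CH2Cl2, 0 °C
Reagents that add atoms: none
Why: Dess–Martin oxidation to the epoxy aldehyde (C14), whose α-carbon C1 is quaternary and cannot epimerise.

Step 17
Reactants: 20 (2R,3R)-2,3-epoxy-5-[(4-methoxybenzyl)oxy]-2-methylpentanal
Product: 21 erythro allylic alcohol, (14S)-carbinol bearing the C12=C13 vinyl group next to the cis-epoxide
Conditions: CH2=CHMgBr, THF, −78 °C
Reagents that add atoms: vinylmagnesium bromide, C=C[Mg]Br
Why: Grignard addition under Felkin–Anh control, the nucleophile coming anti to the epoxide C1–O bond and past the small methyl group C15, should give the erythro (14S) alcohol.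

Step 18
Reactants: 21 erythro allylic alcohol
Product: 22 14-O-tert-butyldimethylsilyl ether of 21
Conditions: TBSCl, imidazole, DMF, rt
Reagents that add atoms: tert-butyl(chloro)dimethylsilane, CC(C)(C)[Si](C)(C)Cl
Why: Silylation with the silyl chloride and imidazole, a silyl triflate being avoided because it acts as a Lewis acid on 2,3-epoxy silyl ethers and triggers hydride-shift rearrangement.

Step 19
Reactants: 22 14-O-TBS ether
Product: 23 primary alcohol at C4 (PMB removed)
Conditions: DDQ, CH2Cl2/pH 7 buffer, 0 °C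
Reagents that add atoms: none
Why: Oxidative cleavage of the PMB ether by DDQ under buffered conditions frees the C4 hydroxyl without touching the epoxide, the silyl ether or the vinyl group.

Step 20
Reactants: 23 primary alcohol
Product: 24 epoxy iodide, C4–I with cis-1,2-epoxide, 14-OTBS and C12=C13 vinyl
Conditions: I2, PPh3, imidazole, CH2Cl2, 0 °C
Reagents that add atoms: iodine, II
Why: Appel-type (Garegg–Samuelsson) iodination of the primary alcohol by displacement on the alkoxyphosphonium ion, with no stereocentre involved.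

Step 21
Reactants: 24 epoxy iodide; 14 lactone core (Z bromoalkene)
Product: 26 open-chain coupling product joined at C4–C5 (C10H=C11Cl2 at one end; C12=C13 vinyl at the other), via lithium alkyl(methoxy)borate 25 (not isolated)
Conditions: 24, 9-MeO-9-BBN, t-BuLi (2.1 equiv), Et2O, −78 °C → rt; then 14, PdCl2(dppf) (5 mol %), AsPh3, K3PO4 (3 M aq.), DMF, rt
Reagents that add atoms: none
Why: B-alkyl Suzuki–Miyaura coupling in which iodine–lithium exchange in the presence of the borinate traps the alkyllithium at once as the ate complex, whose primary alkyl group is transferred after oxidative addition into the Z C5–Br bond with retention, the C–Cl bonds not reacting with this catalyst at rt.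

Step 22
Reactants: 26 open-chain coupling product
Product: 28 14-membered 11-chloro-1,2-epoxy cembranolide (C11–Cl cis to C9; C12 trans to C9), via B-alkyl-9-BBN adduct 27 (not isolated)
Conditions: 9-BBN, THF, rt; then slow addition to Pd2(dba)3 (5 mol %), Xantphos (10 mol %), K3PO4, KF, THF/H2O, 65 °C, 2 mM
Reagents that add atoms: none
Why: Hydroboration of the only monosubstituted alkene puts boron on C12, and intramolecular B-alkyl Suzuki–Miyaura coupling on the 1,1-dichloroalkene takes the chloride trans to C9 (the mono-coupling selectivity known for this catalyst), closing the 14-membered ring.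

Step 23
Reactants: 28 14-membered chloroalkene
Product: 29 14-membered cis-1,2-epoxy cembranolide with C20 trimethylsilyl group (C20 cis to C9), 9-OTIPS, 14-OTBS, free 8-hydroxyl
Conditions: Me3SiCH2MgCl, ZnCl2, THF; then 28, Pd(PtBu3)2 (5 mol %), THF/NMP, rt
Reagents that add atoms: (trimethylsilyl)methylmagnesium chloride, C[Si](C)(C)C[Mg]Cl
Why: Negishi coupling of the alkenyl chloride with retention of geometry gives the 2-substituted allylsilane, the zinc reagent being too mild to attack the lactone or the epoxide.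

Step 24
Reactants: 29 14-membered cis-1,2-epoxy cembranolide allylsilane
Product: 30 2-hydroxy-9-O-triisopropylsilyl-14-O-tert-butyldimethylsilyl briarane lactone
Conditions: MeAlCl2 (2.5 equiv), CH2Cl2, −78 °C → −40 °C; aq. NaHCO3
Reagents that add atoms: none
Why: Proposed new method: MeAlCl2 (one equivalent is spent on the C8 hydroxyl as its aluminium alkoxide, with loss of methane) coordinates the epoxide oxygen, the C1–O bond stretches at the tertiary carbon, C10 of the allylsilane attacks C1 from the side opposite that oxygen, and the cation at C11, β to silicon, loses the silyl group to chloride to give only the exocyclic C11=C20 alkene while the oxygen stays on C2; the closest known reactions are Lewis acid epoxide–allylsilane cyclisations and the transannular epoxide–alkene cyclisations of germacrene and cembrene epoxides, but no briarane has been made this way. Ring A closes 6-endo-trig with respect to the alkene and 6-exo-tet with respect to the epoxide carbon, and the ten-membered ring needs no bond of its own, being the part of the 14-membered ring that is left once C1–C10 exists. C1 is set by inversion at the epoxide carbon whose configuration comes from step 15, and C10 by a chair in which C9 (trans to C12 on the alkene) is equatorial and H10 axial, C2 equatorial and methyl C15 axial on the opposite face, which is the trans ring fusion. The chair with the C14 silyloxy group axial should be preferred because it keeps the C14–O bond out of line with the developing empty orbital at C1 and lines up C14–H instead, on the side of the leaving oxygen where it cannot migrate. The step needs C10 to win over the C5=C6 alkene, over hydride shift from C14 and over ionisation of the allylic C9–O bond: the allylsilane is by far the better nucleophile (C5=C6 is deactivated by the allylic lactone oxygen), and the bulky, weakly basic triisopropylsilyl ether on O9 and the low temperature hold back loss of O9.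

Step 25
Reactants: 30 2-hydroxy briarane lactone
Product: 31 2-O-propanoyl-9-O-TIPS-14-O-TBS briarane lactone
Conditions: (EtCO)2O, Et3N, DMAP (cat.), CH2Cl2, 0 °C → rt
Reagents that add atoms: propanoic anhydride, CCC(=O)OC(=O)CC
Why: DMAP-catalysed acylation of the only secondary hydroxyl, the tertiary C8 hydroxyl being too hindered to react.

Step 26
Reactants: 31 2-O-propanoyl bis-silyl ether
Product: 32 2-O-propanoyl briarane lactone with free 8-, 9- and 14-hydroxyls
Conditions: HF·pyridine, pyridine, THF, 0 °C → rt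
Reagents that add atoms: none
Why: Fluoride-mediated cleavage of both silyl ethers under non-basic conditions, so that the C2 propanoate should not migrate to O14.

Step 27
Reactants: 32 2-O-propanoyl 8,9,14-triol
Product: 33 target
Conditions: Ac2O, pyridine, DMAP (cat.), CH2Cl2, rt
Reagents that add atoms: acetic anhydride, CC(=O)OC(C)=O
Why: Acetylation of the two secondary hydroxyls at C9 and C14, the tertiary C8 hydroxyl staying free as in the target.

**Compound list**

1 | 1,2:5,6-di-O-isopropylidene-α-D-glucofuranose | O[C@@H]1[C@H]2OC(C)(C)O[C@H]2O[C@@H]1[C@H]1COC(C)(C)O1 | starting material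
2 | 1,2:5,6-di-O-isopropylidene-α-D-ribo-hexofuranos-3-ulose | O=C1[C@H]2OC(C)(C)O[C@H]2O[C@@H]1[C@H]1COC(C)(C)O1 | intermediate
3 | tert-butyl propanoate | CCC(=O)OC(C)(C)C | starting material
4 | lithium enolate of tert-butyl propanoate | [Li+].C/C=C(\OC(C)(C)C)[O-] | intermediate (not isolated)
5 | 3-C-[1-(tert-butoxycarbonyl)ethyl]-1,2:5,6-di-O-isopropylidene-α-D-allofuranose (C17 epimers) | CC(C(=O)OC(C)(C)C)[C@]1(O)[C@H]2OC(C)(C)O[C@H]2O[C@@H]1[C@H]1COC(C)(C)O1 | intermediate
6 | 3-C-[1-(tert-butoxycarbonyl)ethyl]-1,2-O-isopropylidene-α-D-allofuranose (C17 epimers) | CC(C(=O)OC(C)(C)C)[C@]1(O)[C@H]2OC(C)(C)O[C@H]2O[C@@H]1[C@H](O)CO | intermediate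
7 | 3-C-[1-(tert-butoxycarbonyl)ethyl]-1,2-O-isopropylidene-α-D-ribo-pentodialdo-1,4-furanose (C17 epimers) | CC(C(=O)OC(C)(C)C)[C@]1(O)[C@H]2OC(C)(C)O[C@H]2O[C@@H]1C=O | intermediate
8 | 3-C-[1-(tert-butoxycarbonyl)ethyl]-6,6-dichloro-5,6-dideoxy-1,2-O-isopropylidene-α-D-ribo-hex-5-enofuranose (C17 epimers) | CC(C(=O)OC(C)(C)C)[C@]1(O)[C@H]2OC(C)(C)O[C@H]2O[C@@H]1C=C(Cl)Cl | intermediate
9 | 3-C-[1-(tert-butoxycarbonyl)ethyl]-6,6-dichloro-5,6-dideoxy-2,3-O-isopropylidene-D-ribo-hex-5-enofuranose (anomers, C17 epimers) | CC(C(=O)OC(C)(C)C)[C@]12OC(C)(C)O[C@H]1C(O)O[C@@H]2C=C(Cl)Cl | intermediate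
10 | open-chain tert-butyl ester: C6H=C5Br2, O7/O8 acetonide, 9-OH, C10H=C11Cl2 (C17 epimers) | CC(C(=O)OC(C)(C)C)[C@@]1(OC(C)(C)O[C@H]1C=C(Br)Br)[C@H](O)C=C(Cl)Cl | intermediate
11 | 9-O-triisopropylsilyl ether of 10 | CC(C(=O)OC(C)(C)C)[C@@]1(OC(C)(C)O[C@H]1C=C(Br)Br)[C@H](O[Si](C(C)C)(C(C)C)C(C)C)C=C(Cl)Cl | intermediate
12 | Z bromoalkene C6H=C5(Br)CH3, O7/O8 acetonide, 9-OTIPS, C10H=C11Cl2 (C17 epimers) | CC(C(=O)OC(C)(C)C)[C@@]1(OC(C)(C)O[C@H]1/C=C(/C)Br)[C@H](O[Si](C(C)C)(C(C)C)C(C)C)C=C(Cl)Cl | intermediate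
13 | γ-lactone with 8-OH, 9-OTIPS, Z bromoalkene, dichloroalkene (C17 epimers) | ClC(Cl)=C[C@@H](O[Si](C(C)C)(C(C)C)C(C)C)[C@@]1(O)[C@H](/C=C(/C)Br)OC(=O)C1C | intermediate
14 | lactone core, (17R), C18 cis to 8-OH | ClC(Cl)=C[C@@H](O[Si](C(C)C)(C(C)C)C(C)C)[C@@]1(O)[C@H](/C=C(/C)Br)OC(=O)[C@@H]1C | intermediate
15 | 3-[(4-methoxybenzyl)oxy]propan-1-ol | COc1ccc(COCCCO)cc1 | starting material
16 | 3-[(4-methoxybenzyl)oxy]propanal | COc1ccc(COCCC=O)cc1 | intermediate
17 | methyl (2Z)-5-[(4-methoxybenzyl)oxy]-2-methylpent-2-enoate | COC(=O)/C(C)=C\CCOCc1ccc(OC)cc1 | intermediate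
18 | (2Z)-5-[(4-methoxybenzyl)oxy]-2-methylpent-2-en-1-ol | OC/C(C)=C\CCOCc1ccc(OC)cc1 | intermediate
19 | (2S,3R)-2,3-epoxy-5-[(4-methoxybenzyl)oxy]-2-methylpentan-1-ol | COc1ccc(COCC[C@H]2O[C@@]2(C)CO)cc1 | intermediate
20 | (2R,3R)-2,3-epoxy-5-[(4-methoxybenzyl)oxy]-2-methylpentanal | COc1ccc(COCC[C@H]2O[C@@]2(C)C=O)cc1 | intermediate
21 | erythro (14S) allylic alcohol with cis-1,2-epoxide, C12=C13 vinyl and 4-OPMB | COc1ccc(COCC[C@H]2O[C@@]2(C)[C@@H](O)C=C)cc1 | intermediate
22 | 14-O-TBS ether of 21 | COc1ccc(COCC[C@H]2O[C@@]2(C)[C@@H](O[Si](C)(C)C(C)(C)C)C=C)cc1 | intermediate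
23 | C4 primary alcohol, cis-1,2-epoxide, 14-OTBS, vinyl | OCC[C@H]1O[C@@]1(C)[C@@H](O[Si](C)(C)C(C)(C)C)C=C | intermediate
24 | C4 iodide, cis-1,2-epoxide, 14-OTBS, vinyl | ICC[C@H]1O[C@@]1(C)[C@@H](O[Si](C)(C)C(C)(C)C)C=C | intermediate
25 | lithium B-methoxy ate complex of the C4-alkyl-9-BBN | [Li+].CO[B-]1(CC[C@H]2O[C@@]2(C)[C@@H](O[Si](C)(C)C(C)(C)C)C=C)C2CCCC1CCC2 | intermediate (not isolated)
26 | open-chain coupling product: lactone core joined C4–C5 to the epoxy chain, C10H=C11Cl2 and C12=C13 vinyl ends | ClC(Cl)=C[C@@H](O[Si](C(C)C)(C(C)C)C(C)C)[C@@]1(O)[C@H](/C=C(/C)CC[C@H]2O[C@@]2(C)[C@@H](O[Si](C)(C)C(C)(C)C)C=C)OC(=O)[C@@H]1C | intermediate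
27 | C12 9-BBN adduct of 26 | ClC(Cl)=C[C@@H](O[Si](C(C)C)(C(C)C)C(C)C)[C@@]1(O)[C@H](/C=C(/C)CC[C@H]2O[C@@]2(C)[C@@H](O[Si](C)(C)C(C)(C)C)CCB2C3CCCC2CCC3)OC(=O)[C@@H]1C | intermediate (not isolated)
28 | 14-membered 11-chloro-1,2-epoxy cembranolide, 9-OTIPS, 14-OTBS, 8-OH | Cl\C1=C/[C@@H](O[Si](C(C)C)(C(C)C)C(C)C)[C@@]2(O)[C@H](/C=C(/C)CC[C@H]3O[C@@]3(C)[C@@H](O[Si](C)(C)C(C)(C)C)CC1)OC(=O)[C@@H]2C | intermediate
29 | 14-membered cis-1,2-epoxy cembranolide with C20 trimethylsilyl group, 9-OTIPS, 14-OTBS, 8-OH | C[Si](C)(C)C\C1=C/[C@@H](O[Si](C(C)C)(C(C)C)C(C)C)[C@@]2(O)[C@H](/C=C(/C)CC[C@H]3O[C@@]3(C)[C@@H](O[Si](C)(C)C(C)(C)C)CC1)OC(=O)[C@@H]2C | intermediate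
30 | 2-hydroxy-9-O-TIPS-14-O-TBS briarane lactone | C=C1CC[C@H](O[Si](C)(C)C(C)(C)C)[C@@]2(C)[C@H]1[C@@H](O[Si](C(C)C)(C(C)C)C(C)C)[C@@]1(O)[C@H](/C=C(/C)CC[C@H]2O)OC(=O)[C@@H]1C | intermediate
31 | 2-O-propanoyl-9-O-TIPS-14-O-TBS briarane lactone | C=C1CC[C@H](O[Si](C)(C)C(C)(C)C)[C@@]2(C)[C@H]1[C@@H](O[Si](C(C)C)(C(C)C)C(C)C)[C@@]1(O)[C@H](/C=C(/C)CC[C@H]2OC(=O)CC)OC(=O)[C@@H]1C | intermediate
32 | 2-O-propanoyl briarane lactone with free 8-, 9-, 14-hydroxyls | C=C1CC[C@H](O)[C@@]2(C)[C@H]1[C@@H](O)[C@@]1(O)[C@H](/C=C(/C)CC[C@H]2OC(=O)CC)OC(=O)[C@@H]1C | intermediate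
33 | target | C=C1CC[C@H](OC(C)=O)[C@@]2(C)[C@H]1[C@@H](OC(C)=O)[C@@]1(O)[C@H](/C=C(/C)CC[C@H]2OC(=O)CC)OC(=O)[C@@H]1C | target

**Step count and risks**

Total step count: 27. Longest linear sequence: 18 steps (steps 1–11 and 21–27, from diacetone-D-glucose); the epoxy iodide branch is steps 12–20.

The three steps most likely to fail:

1. Step 24 (Proposed new method). What may go wrong: ionisation of the allylic C9–O bond with loss of the silyl group (1,4-elimination to a diene), hydride shift from C14 to C1, capture of C1 by the C5=C6 alkene, or closure through the other chair to the cis-fused C10 epimer. Fallback with known chemistry, from 28 back to 30: Negishi methylation of 28 (MeZnCl, Pd(PtBu3)2, THF) should give the 11-methyl 1,2-epoxy cembranolide F1. Titanocene monochloride (Cp2TiCl, trivalent titanium, made from Cp2TiCl2 and Mn in THF) then opens the epoxide homolytically to the tertiary C1 radical (Nugent–RajanBabu opening), which adds across the ring to C10 as in the known titanocene-promoted transannular cyclisations of epoxygermacrolides. The C11 radical is trapped by a second Cp2TiCl and loses β-hydride from the methyl group to give mainly the exocyclic alkene, and hydrolysis of the O2–Ti bond returns 30.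

2. Step 22. What may go wrong: intermolecular coupling to oligomers, or protodeboronation and β-hydride loss when oxidative addition into the C–Cl bond is slower than decay of the borane under hot aqueous base. Fallback from 26 back to 28: the ring is closed as an alkylzinc under anhydrous Negishi conditions. Hydroboration–oxidation of 26 (9-BBN; then NaBO3) should give the primary alcohol F2, I2/PPh3/imidazole the primary iodide F3, and zinc insertion (Zn, LiCl, THF) the alkylzinc iodide F4. Slow addition of F4 to PdCl2(DPEphos) in THF/DMF, the conditions of the trans-selective mono-alkylation of 1,1-dichloroalkenes, should give 28.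

3. Step 21. What may go wrong: the transient primary alkyllithium opens the epoxide two carbons away (closure to a cyclopropyl carbinol) before boron captures it. Fallback from 18 and 14 back to 26: the coupling is done first and the epoxide made afterwards. Alcohol 18 is silylated (TBSCl, imidazole) to the silyl ether F5, the PMB group is removed (DDQ) to give the alcohol F6, and I2/PPh3/imidazole gives the homoallylic iodide F7. Lithiation in the presence of 9-MeO-9-BBN gives the epoxide-free borate F8, and Suzuki coupling with 14 (PdCl2(dppf), K3PO4) the diene F9. HF·pyridine removes the primary allylic silyl ether to give the allylic alcohol F10, and Sharpless epoxidation with L-(+)-diethyl tartrate gives the epoxy alcohol F11. Dess–Martin oxidation gives the epoxy aldehyde F12, vinylmagnesium bromide at −78 °C (aldehyde before lactone) the erythro allylic alcohol F13, and TBSCl/imidazole then gives 26.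

Further compounds
F1 | step 24 | 11-methyl 1,2-epoxy cembranolide, 9-OTIPS, 14-OTBS | C\C1=C/[C@@H](O[Si](C(C)C)(C(C)C)C(C)C)[C@@]2(O)[C@H](/C=C(/C)CC[C@H]3O[C@@]3(C)[C@@H](O[Si](C)(C)C(C)(C)C)CC1)OC(=O)[C@@H]2C
F2 | step 22 | C12 primary alcohol from 26 | ClC(Cl)=C[C@@H](O[Si](C(C)C)(C(C)C)C(C)C)[C@@]1(O)[C@H](/C=C(/C)CC[C@H]2O[C@@]2(C)[C@@H](O[Si](C)(C)C(C)(C)C)CCO)OC(=O)[C@@H]1C
F3 | step 22 | C12 primary iodide | ClC(Cl)=C[C@@H](O[Si](C(C)C)(C(C)C)C(C)C)[C@@]1(O)[C@H](/C=C(/C)CC[C@H]2O[C@@]2(C)[C@@H](O[Si](C)(C)C(C)(C)C)CCI)OC(=O)[C@@H]1C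
F4 | step 22 | C12 alkylzinc iodide | ClC(Cl)=C[C@@H](O[Si](C(C)C)(C(C)C)C(C)C)[C@@]1(O)[C@H](/C=C(/C)CC[C@H]2O[C@@]2(C)[C@@H](O[Si](C)(C)C(C)(C)C)CC[Zn]I)OC(=O)[C@@H]1C
F5 | step 21 | TBS ether of 18 | CC(C)(C)[Si](C)(C)OC/C(C)=C\CCOCc1ccc(OC)cc1
F6 | step 21 | (3Z)-5-[(tert-butyldimethylsilyl)oxy]-4-methylpent-3-en-1-ol | CC(C)(C)[Si](C)(C)OC/C(C)=C\CCO
F7 | step 21 | (2Z)-1-[(tert-butyldimethylsilyl)oxy]-5-iodo-2-methylpent-2-ene | CC(C)(C)[Si](C)(C)OC/C(C)=C\CCI
F8 | step 21 | lithium B-methoxy ate complex of the alkyl-9-BBN from F7 | [Li+].CO[B-]1(CC/C=C(/C)CO[Si](C)(C)C(C)(C)C)C2CCCC1CCC2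
F9 | step 21 | lactone core joined C4–C5 to the Z allylic silyl ether chain | ClC(Cl)=C[C@@H](O[Si](C(C)C)(C(C)C)C(C)C)[C@@]1(O)[C@H](/C=C(/C)CC/C=C(/C)CO[Si](C)(C)C(C)(C)C)OC(=O)[C@@H]1C
F10 | step 21 | C14 primary Z allylic alcohol | ClC(Cl)=C[C@@H](O[Si](C(C)C)(C(C)C)C(C)C)[C@@]1(O)[C@H](/C=C(/C)CC/C=C(/C)CO)OC(=O)[C@@H]1C
F11 | step 21 | cis-1,2-epoxy C14 primary alcohol | ClC(Cl)=C[C@@H](O[Si](C(C)C)(C(C)C)C(C)C)[C@@]1(O)[C@H](/C=C(/C)CC[C@H]2O[C@@]2(C)CO)OC(=O)[C@@H]1C
F12 | step 21 | cis-1,2-epoxy C14 aldehyde | ClC(Cl)=C[C@@H](O[Si](C(C)C)(C(C)C)C(C)C)[C@@]1(O)[C@H](/C=C(/C)CC[C@H]2O[C@@]2(C)C=O)OC(=O)[C@@H]1C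
F13 | step 21 | erythro (14S) allylic alcohol, 14-OH form of 26 | ClC(Cl)=C[C@@H](O[Si](C(C)C)(C(C)C)C(C)C)[C@@]1(O)[C@H](/C=C(/C)CC[C@H]2O[C@@]2(C)[C@@H](O)C=C)OC(=O)[C@@H]1C
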